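## Analysis of the target

The target is a cis-fused decalin of the eudesmane type with a ketone at C8, an isopropyl group at C7, an acetoxy and a methyl group at C4, and an epoxyangelate ester at C3. Numbering used throughout: ring A = C1, C2, C3, C4, C5, C10; ring B = C5, C6, C7, C8, C9, C10; α is the face of ring A that bears both oxygen substituents, β the opposite face. The SMILES reads as 3R, 4S, 5S, 7R, 10R on the bicycle, that is 3α-acyloxy, 4α-acetoxy with 4β-methyl, 5β-H, 7β-isopropyl and 10β-methyl; the acid part is 2S,3S, the cis (angelate-derived) 2,3-dimethyloxirane-2-carboxylate. H5 and the C10 methyl are cis. In the chair–chair conformer with C9 axial on ring A, the C3 ester, the C4 methyl and the C7 isopropyl group are equatorial and the C4 acetoxy group is axial, syn to C9. C7 therefore has the thermodynamically preferred configuration next to the C8 ketone, whereas C5 and C10 must be set kinetically. Sensitive groups are the glycidic ester (acid, nucleophiles), the tertiary acetate beside a secondary ester (acyl migration, elimination) and the C8 ketone with enolisable C7 and C9. The hard points are the quaternary C10 with its absolute configuration, the cis ring fusion next to it, the fully substituted C4 with oxygen on the same face as O3, and the acylation of a hindered cis-diol with two different acyl groups. The route rests on one relationship: if C4 is a ketone, C5 is its α-carbon and C10 its β-carbon. A ring A cyclohexenone carrying the C9–C6 chain on its β-carbon can therefore take up the C10 methyl group by conjugate addition and use the resulting C5 enolate to close ring B onto C6.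

## Retrosynthetic reasoning

The C8 carbonyl of 32 is traced back to the exocyclic methylidene group of 30; only the C8=CH2 bond is cut. This keeps C8 as a ketone equivalent that is inert to enolate chemistry, organomagnesium addition and acylation, so C7 and C9 cannot enolise before the end. The forward step is an ozonolysis of the only alkene in 30, through ozonide 31.

The two ester C–O bonds are cut next: the acetate at O4 (30 from 29) and the epoxy ester at O3 (29 from diol 23 and acid 27, through anhydride 28). The secondary, equatorial 3-hydroxyl is acylated first because it is the only hydroxyl of 23 that reacts under mild activation; the tertiary, axial 4-hydroxyl is then forced with a small acyl donor. The reverse order would leave an acetate beside a free secondary hydroxyl and invite acyl migration.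

Acid 27 is taken back by oxidation level to epoxy alcohol 26, by its epoxide C–O bonds to allylic alcohol 25, and by reduction to acid 24. The Z geometry of 24 fixes the cis relationship of the carboxyl carbon and the C3' methyl, and the primary allylic alcohol is what a tartrate-controlled epoxidation needs.

In 23 the C4–methyl bond is cut, which gives α-hydroxy ketone 22. The forward addition must bring the methyl group to the β face of C4. The 3α-oxygen can chelate, and the axial C9 blocks the α face, so equatorial attack is expected to give the 4α-hydroxyl cis to O3.

The C3–O bond of 22 is cut back to ketone 20, by way of the epimeric ketol 21. C3 is the less hindered α-carbon of the C4 ketone (CH2 against the ring-fusion CH), so kinetic enolisation is regioselective. The oxidant is expected on the β face (21); since C3 stays enolisable, the equatorial 3α-epimer 22 is reached by equilibration.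

Ketone 20 is cut at two bonds, C10–CH3 and C5–C6, leading to enone 16 and reagent 17. Cutting here, and not at C9–C10 or C4–C5, removes ring B, the quaternary centre and the ring-fusion centre in one operation; what is left is a monocyclic 3-substituted cyclohexenone with one remote stereocentre. The forward reaction must add methyl to one face of the enone β-carbon under catalyst control, and the enolate so formed (18, activated as 19) must alkylate on carbon with the internal iodide to give the cis-fused ring.

Iodide 16 comes from alcohol 15 and silyl ether 14 by functional group interchange. Compound 14 is cut at the bond between the ring carbon (future C10) and the allylic CH2 (future C9) into allylic chloride 10 and vinylogous ester 11. The allyl unit has two identical CH2 termini, so organomagnesium 12 has no regiochemical choice, and the 1,2-adduct 13 collapses in acid to the transposed enone with the chain on the β-carbon.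

Chloride 10 is taken back through alkene 9 and methyl ketone 8 to Weinreb amide 6 and its alcohol 5, then to the hydroxymethylated imide 4, imide 3, auxiliary 1 and acid chloride 2. The only stereocentre of the chain (future C7) is made as the α-carbon of an acyl oxazolidinone, where a one-carbon oxygenated electrophile is introduced under auxiliary control. The acyl carbon becomes C8 with its methylidene group and the hydroxymethyl carbon becomes C6.

## Alternatives that were turned down

Alternative 1: Methoxyquinone Diels–Alder.
- Disconnection: C5–C6 and C9–C10, ring B by a [4+2] addition. Ring A is 2-methoxy-5-methyl-1,4-benzoquinone A1 and the C6–C9 unit is 2-(tert-butyldimethylsilyloxy)-3-isopropylbuta-1,3-diene A2.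
- Forward key step: a chiral Lewis acid from TiCl2(OiPr)2 A3 and enantiopure 1,1'-bi-2-naphthol A4 activates A1. A2 adds to the methyl-bearing double bond (the methoxy-bearing one is a deactivated vinylogous ester) and gives the cis-fused enedione A5 with the C8 oxygen as a silyl enol ether.
- For it: two simple partners give the whole bicycle in one step. The cis fusion follows from the suprafacial mechanism and not from a conformational argument, so on this point it is stronger than the chosen route. The regiochemistry is sound, since the nucleophilic diene terminus C9 bonds to C10, β to the more ketone-like C4 carbonyl.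
- Against it: A5 has oxygen at C1, C3 and C4, but the target has none at C1. The C1 carbonyl, neopentylic to C10, must be removed; the C2–C3 enol ether must be reduced with control at C3; and this must be done beside a second enol ether at C8. These redox and protection steps use up the early brevity. An enantioselective quinone Diels–Alder that forms a quaternary centre with a hindered, hydrolysis-prone 2,3-disubstituted diene is demanding.
- Comparison: the chosen strategy is more linear, but it delivers ring A with a single oxygen exactly at C4 and C8 already masked, so every later step builds towards the target and none removes functionality.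

Alternative 2: Enone–allene photocycloaddition.
- Disconnection: C9–C10, with a temporary C5–C8 bond, by a [2+2] photocycloaddition.
- Forward key step: irradiated 3-methylcyclohex-2-enone A6 adds allene A7 head-to-head and gives the cis-fused methylidenecyclobutane A8.
- For it: the cheapest possible materials; the quaternary C10 and a cis ring junction come in one step; the regiochemistry is well behaved. A8 already shows the C4 ketone and C8 methylidene pattern of 20. In cost and brevity of the first step it is stronger than the chosen route.
- Against it: A8 lacks C6, C7 and the isopropyl group. The C5–C8 bond must be broken again, and ring B must then be built by two further C–C bond formations with fresh control of C5 and C7. The photoreaction has no handle for absolute configuration, so a resolution or an auxiliary would be needed for a single enantiomer.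
- Comparison: the chosen key step gives 20, which is in effect A8 with C6, C7 and the isopropyl group in place and enantiocontrolled, at the price of a longer precursor synthesis.

Alternative 3: α-Ketol ring expansion.
- Disconnection: C4–C5, by an α-ketol shift that expands a five-membered ring to ring A.
- Forward key step: the tertiary acetyl carbinol A9 on a cis-hydrindane, held as a chelate by Al(OtBu)3 A10, shifts C5 from the carbinol carbon to the acetyl carbon and gives the 4α-hydroxy-4β-methyl-3,8-dione A11.
- For it: the fully substituted C4 carbinol and its methyl group arise in one stereospecific suprafacial step, and the C3 ketone that remains should reduce from the axial direction to the equatorial 3α-alcohol. On C3 and C4 it is stronger than the chosen route, whose steps 12 to 14 are its softest part.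
- Against it: A9 already contains the quaternary C10, the cis fusion, C7 and a tertiary carbinol of defined configuration. The hard problems move into a precursor for which no short enantioselective access is evident. The shift is reversible, and either ring bond at the carbinol carbon (to C5 or to C2) can migrate, so the regiochemistry rests on thermodynamics. The free C8 ketone is exposed to a Lewis acidic alkoxide.
- Comparison: the chosen strategy solves C10, C5 and the absolute configuration in one catalytic step and leaves only well-precedented functionalisation for ring A.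

Key step: step 11

Remark on the ligand: the copper step is defined by the face that must be attacked (the Si face of the enone β-carbon, which gives 10R). The phosphoramidite antipode is chosen for that face; both antipodes are accessible.

Remark on numbering: metal enolates, alkoxides and carboxylates that differ from a numbered compound only by exchange of a proton for a metal carry its number. Other species that persist in the flask until the next reagent or the work-up are numbered separately.

## Route

Step 1
Reactants: 1 (R)-4-benzyl-1,3-oxazolidin-2-one; 2 3-methylbutanoyl chloride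
Product: 3 (R)-4-benzyl-3-(3-methylbutanoyl)-1,3-oxazolidin-2-one
Conditions: n-BuLi, THF, −78 °C; then 2, −78 → 0 °C
Reagents that add atoms: none
Why: N-Acylation of the lithiated oxazolidinone (attachment of the Evans auxiliary); no stereocentre is formed and the auxiliary centre is not touched.

Step 2
Reactants: 3 (R)-4-benzyl-3-(3-methylbutanoyl)-1,3-oxazolidin-2-one
Product: 4 (R)-4-benzyl-3-[(S)-2-(hydroxymethyl)-3-methylbutanoyl]-1,3-oxazolidin-2-one
Conditions: TiCl4, iPr2NEt, CH2Cl2, 0 °C; then 1,3,5-trioxane, TiCl4, 0 °C
Reagents that add atoms: 1,3,5-trioxane, C1OCOCO1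
Why: Evans titanium-enolate hydroxymethylation: the chelated Z-enolate is attacked by the TiCl4-activated formaldehyde equivalent on the face opposite the benzyl group, which sets the future C7 as S in 4. This is the facial sense known for alkylation of the same chelated enolate, so the R auxiliary is the one required.

Step 3
Reactants: 4 (R)-4-benzyl-3-[(S)-2-(hydroxymethyl)-3-methylbutanoyl]-1,3-oxazolidin-2-one
Product: 5 (S)-2-(hydroxymethyl)-N-methoxy-N,3-dimethylbutanamide
Conditions: MeNHOMe·HCl, AlMe3, CH2Cl2, −15 → 0 °C
Reagents that add atoms: N,O-dimethylhydroxylamine hydrochloride, CNOC.Cl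
Why: Weinreb transamination of a β-hydroxy imide; the aluminium alkoxide of the free hydroxyl directs aminolysis to the exocyclic carbonyl. No enolate is formed, so the α-centre is kept, and auxiliary 1 is recovered.

Step 4
Reactants: 5 (S)-2-(hydroxymethyl)-N-methoxy-N,3-dimethylbutanamide
Product: 6 (S)-2-{[(tert-butyldimethylsilyl)oxy]methyl}-N-methoxy-N,3-dimethylbutanamide
Conditions: TBSCl, imidazole, DMF, rt
Reagents that add atoms: tert-butyldimethylsilyl chloride, C[Si](C)(Cl)C(C)(C)C
Why: Silyl ether formation at the primary hydroxyl (imidazole-promoted silylation); the ether must survive two organomagnesium steps, the titanium methylenation and the chlorination.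

Step 5
Reactants: 6 (S)-2-{[(tert-butyldimethylsilyl)oxy]methyl}-N-methoxy-N,3-dimethylbutanamide
Product: 8 (S)-3-{[(tert-butyldimethylsilyl)oxy]methyl}-4-methylpentan-2-one, via bromomagnesium hemiaminal chelate 7 (not isolated)
Conditions: MeMgBr, THF, 0 °C; aq. NH4Cl
Reagents that add atoms: methylmagnesium bromide, C[Mg]Br
Why: Weinreb ketone synthesis: the chelated tetrahedral adduct 7 stops at mono-addition and releases the ketone only on work-up. The cold, buffered quench protects the enolisable α-centre and avoids β-elimination of the silyloxy group.

Step 6
Reactants: 8 (S)-3-{[(tert-butyldimethylsilyl)oxy]methyl}-4-methylpentan-2-one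
Product: 9 tert-butyldimethyl{[(2R)-3-methyl-2-(propan-2-yl)but-3-en-1-yl]oxy}silane
Conditions: Cp2TiMe2, toluene, 65 °C, dark
Reagents that add atoms: dimethyltitanocene Cp2TiMe2, [CH3-].[CH3-].[Ti+4].c1cc[cH-]c1.c1cc[cH-]c1
Why: Petasis methylenation through a titanium carbene; it is non-basic, so the α-stereocentre and the β-silyloxy group are kept where a phosphorus ylide could enolise the ketone. The descriptor changes from S to R only because the former carbonyl carbon drops in priority.

Step 7
Reactants: 9 tert-butyldimethyl{[(2R)-3-methyl-2-(propan-2-yl)but-3-en-1-yl]oxy}silane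
Product: 10 tert-butyl{[(2R)-3-(chloromethyl)-2-(propan-2-yl)but-3-en-1-yl]oxy}dimethylsilane
Conditions: Ca(OCl)2, CO2 (solid), CH2Cl2–H2O, 0 °C
Reagents that add atoms: calcium hypochlorite Ca(OCl)2, [Ca+2].[O-]Cl.[O-]Cl
Why: Ene-type allylic chlorination with hypochlorous acid: chlorine adds to the terminal CH2 and the proton is lost from the methyl group, not from the hindered methine, as with the isopropenyl groups of terpenes. The stereocentre is not involved.

Step 8
Reactants: 10 tert-butyl{[(2R)-3-(chloromethyl)-2-(propan-2-yl)but-3-en-1-yl]oxy}dimethylsilane; 11 3-ethoxycyclohex-2-en-1-one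
Product: 14 3-[(3R)-3-{[(tert-butyldimethylsilyl)oxy]methyl}-4-methyl-2-methylidenepentyl]cyclohex-2-en-1-one, via allylmagnesium chloride 12 (not isolated), via chloromagnesium 1,2-adduct 13 (not isolated)
Conditions: Mg (activated), THF, 0 °C, slow addition of 10; then 11, 0 °C; then 1 M HCl, 0 °C
Reagents that add atoms: water, O (the enone oxygen of 14 comes from the aqueous acid)
Why: Grignard formation followed by the Stork–Danheiser sequence: 1,2-addition to the vinylogous ester and acid-induced hydrolysis with carbonyl transposition. The two allyl termini of 12 are identical, so no regiochemistry arises; brief cold acid leaves the primary silyl ether and the skipped diene intact.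

Step 9
Reactants: 14 3-[(3R)-3-{[(tert-butyldimethylsilyl)oxy]methyl}-4-methyl-2-methylidenepentyl]cyclohex-2-en-1-one
Product: 15 3-[(3R)-3-(hydroxymethyl)-4-methyl-2-methylidenepentyl]cyclohex-2-en-1-one
Conditions: HF·pyridine, pyridine–THF, 0 °C → rt
Reagents that add atoms: none
Why: Fluoride-mediated desilylation under buffered, non-basic conditions, so that the doubly allylic CH2 of the skipped dienone is not deprotonated and the alkene does not move into conjugation.

Step 10
Reactants: 15 3-[(3R)-3-(hydroxymethyl)-4-methyl-2-methylidenepentyl]cyclohex-2-en-1-one
Product: 16 3-[(3R)-3-(iodomethyl)-4-methyl-2-methylidenepentyl]cyclohex-2-en-1-one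
Conditions: PPh3, I2, imidazole, CH2Cl2, 0 °C → rt, dark
Reagents that add atoms: iodine, [I][I]
Why: Appel-type iodination (Garegg–Samuelsson conditions): SN2 displacement of the oxyphosphonium group at the primary carbon. The adjacent stereocentre is not a reacting centre and keeps its configuration.

Step 11
Reactants: 16 3-[(3R)-3-(iodomethyl)-4-methyl-2-methylidenepentyl]cyclohex-2-en-1-one; 17 trimethylaluminium
Product: 20 cis-decalone (5S,7R,10R)-10β-methyl-7β-isopropyl-8-methylidene-5β-H-decalin-4-one, via dimethylaluminium enolate 18 (not isolated), via lithium trimethylaluminate enolate 19 (not isolated)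
Conditions: CuTC [Cu(O2C-2-thienyl), 5 mol %], biphenol-derived bis(1-arylethyl)amine phosphoramidite L* (10 mol %), 17, Et2O, −30 °C; then MeLi, THF, −30 °C; then HMPA, −30 °C → rt; aq. NH4Cl
Reagents that add atoms: none
Why: Copper-catalysed asymmetric conjugate addition followed by intramolecular enolate alkylation, a Michael-initiated ring closure. Methyl passes from 17 to the copper–phosphoramidite complex, which binds the enone as a π-complex and forms the C10–CH3 bond through a σ-copper intermediate, leaving the regiodefined enolate 18 (O–Al on C4, C4=C5). MeLi converts 18 into the aluminate 19, whose enolate carbon C5 displaces iodide at C6 in an SN2 reaction. The closest known chemistry is the copper–phosphoramidite addition of trialkylaluminium reagents to 3-substituted cyclohex-2-enones with alkylation of the aluminium enolate after MeLi activation, together with the conjugate addition–cycloalkylation annulations of cuprate chemistry. Ring B closes in a 6-exo-tet mode with the enolate double bond outside the new ring. C10 is set by the ligand, whose chosen antipode sends methyl to the Si face of the β-carbon; the remote C7 centre should not override it. C5 is set by the substrate: the new bond must form perpendicular to the enolate plane while the chain sits equatorial on C10, and this is possible only on the face cis to the chain, which gives 5β-H with 10β-methyl. The step needs 1,4- over 1,2-addition (copper transfer), survival of the β-branched primary iodide until the ate complex forms, and C- over O-alkylation (O-alkylation would need an eight-membered ring).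

Step 12
Reactants: 20 cis-decalone (5S,7R,10R)-10β-methyl-7β-isopropyl-8-methylidene-5β-H-decalin-4-one
Product: 21 (3S,5S,7R,10R)-3β-hydroxy derivative of 20
Conditions: KN(SiMe3)2, THF, −78 °C; then 2-(phenylsulfonyl)-3-phenyloxaziridine, −78 °C; aq. NH4Cl
Reagents that add atoms: 2-(phenylsulfonyl)-3-phenyloxaziridine, O=S(=O)(N1OC1c1ccccc1)c1ccccc1
Why: Kinetic enolate formation and Davis oxaziridine hydroxylation: the base removes a C3 proton (CH2) and not the hindered ring-fusion proton at C5. Axial attack on the C3=C4 enolate, in the half-chair that keeps C9 pseudoaxial on the α face, comes from the β face, so the 3β-alcohol is expected as the main epimer; any 3α-epimer is carried along, because both converge in step 13.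

Step 13
Reactants: 21 (3S,5S,7R,10R)-3β-hydroxy derivative of 20
Product: 22 (3R,5S,7R,10R)-3α-hydroxy-10β-methyl-7β-isopropyl-8-methylidene-5β-H-decalin-4-one
Conditions: DBU (cat.), toluene, 0 °C → rt, followed until the epimer composition no longer changes
Reagents that add atoms: none
Why: Base-catalysed epimerisation of an α-ketol through its enediolate (thermodynamic control). The 3α-hydroxyl is equatorial and hydrogen-bonded to the carbonyl in the conformer with C9 axial on ring A, whereas the 3β-epimer must hold the hydroxyl axial or flip to a conformer with the C10 methyl and the isopropyl group axial. The tertiary C5–H is much slower to exchange than the activated C3–H.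

Step 14
Reactants: 22 (3R,5S,7R,10R)-3α-hydroxy-10β-methyl-7β-isopropyl-8-methylidene-5β-H-decalin-4-one
Product: 23 (3R,4S,5S,7R,10R)-8-methylidene-5β-eudesmane-3α,4α-diol
Conditions: MeMgBr (excess), THF, −78 → 0 °C; aq. NH4Cl
Reagents that add atoms: methylmagnesium bromide, C[Mg]Br
Why: Chelation-assisted Grignard addition to an α-alkoxy ketone: the first equivalent forms the magnesium alkoxide at O3, which chelates and activates the C4 carbonyl. Methyl then attacks equatorially from the β face, because the axial path on the α face is blocked by the syn-axial C9; this gives 4β-methyl and 4α-hydroxyl cis to O3.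

Step 15
Reactants: 24 angelic acid [(Z)-2-methylbut-2-enoic acid]
Product: 25 (Z)-2-methylbut-2-en-1-ol
Conditions: LiAlH4, Et2O, 0 °C
Reagents that add atoms: none
Why: Hydride reduction of the carboxylic acid to the allylic alcohol; in ether at low temperature the trisubstituted alkene is neither reduced nor isomerised, so the Z geometry is kept.

Step 16
Reactants: 25 (Z)-2-methylbut-2-en-1-ol
Product: 26 [(2R,3S)-2,3-dimethyloxiran-2-yl]methanol
Conditions: Ti(OiPr)4 (10 mol %), D-(−)-diethyl tartrate (12 mol %), t-BuOOH, 4 Å molecular sieves, CH2Cl2, −20 °C
Reagents that add atoms: tert-butyl hydroperoxide, CC(C)(C)OO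
Why: Sharpless asymmetric epoxidation: the D-tartrate complex delivers oxygen to the alkene face that gives 2R,3S. The facial rule was checked against the known outcomes for geraniol and nerol; the cis relation of the two ring substituents follows from the Z alkene.

Step 17
Reactants: 26 [(2R,3S)-2,3-dimethyloxiran-2-yl]methanol
Product: 27 (2S,3S)-2,3-dimethyloxirane-2-carboxylic acid
Conditions: RuCl3 (cat.), NaIO4, CCl4–MeCN–H2O, rt
Reagents that add atoms: water, O (through the aldehyde hydrate; sodium periodate NaIO4, [Na+].[O-]I(=O)(=O)=O, is the terminal oxidant)
Why: RuO4 oxidation of a primary epoxy alcohol to the glycidic acid, a standard follow-up to the epoxidation that leaves the oxirane intact. The descriptor at C2 changes from R to S only because the carboxyl carbon gains priority.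

Step 18
Reactants: 27 (2S,3S)-2,3-dimethyloxirane-2-carboxylic acid; 23 (3R,4S,5S,7R,10R)-8-methylidene-5β-eudesmane-3α,4α-diol
Product: 29 (3R,4S,5S,7R,10R)-4α-hydroxy-8-methylidene-5β-eudesman-3α-yl (2S,3S)-2,3-dimethyloxirane-2-carboxylate, via mixed anhydride 28 (not isolated)
Conditions: 27, 2,4,6-trichlorobenzoyl chloride, Et3N, THF, rt; then 23, DMAP, toluene, rt → 40 °C
Reagents that add atoms: none
Why: Yamaguchi esterification: DMAP opens the mixed anhydride 28 at the aliphatic carbonyl and the acylpyridinium ion acylates the secondary equatorial 3-hydroxyl. The tertiary axial 4-hydroxyl does not react under these conditions, and the non-acidic medium spares the epoxide.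

Step 19
Reactants: 29 (3R,4S,5S,7R,10R)-4α-hydroxy-8-methylidene-5β-eudesman-3α-yl (2S,3S)-2,3-dimethyloxirane-2-carboxylate
Product: 30 (3R,4S,5S,7R,10R)-4α-acetoxy-8-methylidene-5β-eudesman-3α-yl (2S,3S)-2,3-dimethyloxirane-2-carboxylate
Conditions: Ac2O (excess), DMAP, Et3N, CH2Cl2, 40 °C
Reagents that add atoms: acetic anhydride, CC(=O)OC(C)=O
Why: DMAP-catalysed acetylation of a tertiary alcohol (nucleophilic acyl-transfer catalysis) with a small acyl donor in excess. The basic, non-Lewis-acidic conditions leave the epoxide, the ester and the 1,1-disubstituted alkene untouched, and the C4 configuration is not involved.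

Step 20
Reactants: 30 (3R,4S,5S,7R,10R)-4α-acetoxy-8-methylidene-5β-eudesman-3α-yl (2S,3S)-2,3-dimethyloxirane-2-carboxylate
Product: 32 target CNP0221066.1 (3R,4S,5S,7R,10R)-4α-acetoxy-8-oxo-5β-eudesman-3α-yl (2S,3S)-2,3-dimethyloxirane-2-carboxylate, via secondary ozonide 31 (not isolated)
Conditions: O3, CH2Cl2, −78 °C; then Me2S, −78 °C → rt
Reagents that add atoms: ozone, [O-][O+]=O
Why: Ozonolysis with reductive work-up: the methylidene group is the only ozone-reactive site, and the neutral conditions do not touch the esters or the epoxide. C7 keeps its equatorial 7β configuration, which is also the thermodynamic one beside the new ketone.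

## Compound list

1 | (R)-4-benzyl-1,3-oxazolidin-2-one | O=C1OC[C@@H](Cc2ccccc2)N1 | starting material
2 | 3-methylbutanoyl chloride | CC(C)CC(=O)Cl | starting material
3 | (R)-4-benzyl-3-(3-methylbutanoyl)-1,3-oxazolidin-2-one | CC(C)CC(=O)N1[C@H](Cc2ccccc2)COC1=O | intermediate
4 | (R)-4-benzyl-3-[(S)-2-(hydroxymethyl)-3-methylbutanoyl]-1,3-oxazolidin-2-one | CC(C)[C@@H](CO)C(=O)N1[C@H](Cc2ccccc2)COC1=O | intermediate
5 | (S)-2-(hydroxymethyl)-N-methoxy-N,3-dimethylbutanamide | CC(C)[C@@H](CO)C(=O)N(C)OC | intermediate
6 | (S)-2-{[(tert-butyldimethylsilyl)oxy]methyl}-N-methoxy-N,3-dimethylbutanamide | CC(C)[C@@H](CO[Si](C)(C)C(C)(C)C)C(=O)N(C)OC | intermediate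
7 | bromomagnesium hemiaminal chelate from 6 and MeMgBr (new carbinol centre undefined) | CC(C)[C@@H](CO[Si](C)(C)C(C)(C)C)C(C)(O[Mg]Br)N(C)OC | intermediate (not isolated)
8 | (S)-3-{[(tert-butyldimethylsilyl)oxy]methyl}-4-methylpentan-2-one | CC(C)[C@@H](CO[Si](C)(C)C(C)(C)C)C(C)=O | intermediate
9 | tert-butyldimethyl{[(2R)-3-methyl-2-(propan-2-yl)but-3-en-1-yl]oxy}silane | CC(C)[C@@H](CO[Si](C)(C)C(C)(C)C)C(C)=C | intermediate
10 | tert-butyl{[(2R)-3-(chloromethyl)-2-(propan-2-yl)but-3-en-1-yl]oxy}dimethylsilane | CC(C)[C@@H](CO[Si](C)(C)C(C)(C)C)C(=C)CCl | intermediate
11 | 3-ethoxycyclohex-2-en-1-one | CCOC1=CC(=O)CCC1 | starting material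
12 | allylmagnesium chloride from 10: {2-[(2R)-1-(tert-butyldimethylsilyloxy)-3-methylbutan-2-yl]prop-2-en-1-yl}magnesium chloride | CC(C)[C@@H](CO[Si](C)(C)C(C)(C)C)C(=C)C[Mg]Cl | intermediate (not isolated)
13 | chloromagnesium alkoxide of the 1,2-adduct of 12 to 11 (both epimers at the carbinol carbon) | CCOC1=CC(O[Mg]Cl)(CC(=C)[C@@H](C(C)C)CO[Si](C)(C)C(C)(C)C)CCC1 | intermediate (not isolated)
14 | 3-[(3R)-3-{[(tert-butyldimethylsilyl)oxy]methyl}-4-methyl-2-methylidenepentyl]cyclohex-2-en-1-one | O=C1C=C(CC(=C)[C@@H](C(C)C)CO[Si](C)(C)C(C)(C)C)CCC1 | intermediate
15 | 3-[(3R)-3-(hydroxymethyl)-4-methyl-2-methylidenepentyl]cyclohex-2-en-1-one | O=C1C=C(CC(=C)[C@@H](C(C)C)CO)CCC1 | intermediate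
16 | 3-[(3R)-3-(iodomethyl)-4-methyl-2-methylidenepentyl]cyclohex-2-en-1-one | O=C1C=C(CC(=C)[C@@H](C(C)C)CI)CCC1 | intermediate (precursor of the key step)
17 | trimethylaluminium | C[Al](C)C | starting material
18 | dimethylaluminium enolate after methyl addition (O–Al on C4, C4=C5, 10R, 7R) | C[Al](C)OC1=C[C@@](C)(CC(=C)[C@@H](C(C)C)CI)CCC1 | intermediate (not isolated)
19 | lithium trimethylaluminate enolate formed from 18 and MeLi | [Li+].C[Al-](C)(C)OC1=C[C@@](C)(CC(=C)[C@@H](C(C)C)CI)CCC1 | intermediate (not isolated)
20 | cis-decalone (5S,7R,10R)-10β-methyl-7β-isopropyl-8-methylidene-5β-H-decalin-4-one | O=C1CCC[C@]2(C)CC(=C)[C@@H](C(C)C)C[C@@H]21 | intermediate (product of the key step)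
21 | (3S,5S,7R,10R)-3β-hydroxy-10β-methyl-7β-isopropyl-8-methylidene-5β-H-decalin-4-one | O=C1[C@@H](O)CC[C@]2(C)CC(=C)[C@@H](C(C)C)C[C@@H]21 | intermediate
22 | (3R,5S,7R,10R)-3α-hydroxy-10β-methyl-7β-isopropyl-8-methylidene-5β-H-decalin-4-one | O=C1[C@H](O)CC[C@]2(C)CC(=C)[C@@H](C(C)C)C[C@@H]21 | intermediate
23 | (3R,4S,5S,7R,10R)-8-methylidene-5β-eudesmane-3α,4α-diol | O[C@]1(C)[C@H](O)CC[C@]2(C)CC(=C)[C@@H](C(C)C)C[C@@H]21 | intermediate
24 | angelic acid, (Z)-2-methylbut-2-enoic acid | C/C=C(/C)C(=O)O | starting material
25 | (Z)-2-methylbut-2-en-1-ol | C/C=C(/C)CO | intermediate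
26 | [(2R,3S)-2,3-dimethyloxiran-2-yl]methanol | OC[C@@]1(C)O[C@H]1C | intermediate
27 | (2S,3S)-2,3-dimethyloxirane-2-carboxylic acid | OC(=O)[C@@]1(C)O[C@H]1C | intermediate
28 | (2S,3S)-2,3-dimethyloxirane-2-carboxylic 2,4,6-trichlorobenzoic anhydride | O=C(OC(=O)c1c(Cl)cc(Cl)cc1Cl)[C@@]1(C)O[C@H]1C | intermediate (not isolated)
29 | (3R,4S,5S,7R,10R)-4α-hydroxy-8-methylidene-5β-eudesman-3α-yl (2S,3S)-2,3-dimethyloxirane-2-carboxylate | O[C@]1(C)[C@H](OC(=O)[C@@]2(C)O[C@H]2C)CC[C@]2(C)CC(=C)[C@@H](C(C)C)C[C@@H]21 | intermediate
30 | (3R,4S,5S,7R,10R)-4α-acetoxy-8-methylidene-5β-eudesman-3α-yl (2S,3S)-2,3-dimethyloxirane-2-carboxylate | CC(=O)O[C@]1(C)[C@H](OC(=O)[C@@]2(C)O[C@H]2C)CC[C@]2(C)CC(=C)[C@@H](C(C)C)C[C@@H]21 | intermediate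
31 | secondary ozonide of 30 (spiro-1,2,4-trioxolane at C8, both C8 epimers) | CC(=O)O[C@]1(C)[C@H](OC(=O)[C@@]2(C)O[C@H]2C)CC[C@]2(C)CC3(OCOO3)[C@@H](C(C)C)C[C@@H]21 | intermediate (not isolated)
32 | CNP0221066.1, (3R,4S,5S,7R,10R)-4α-acetoxy-8-oxo-5β-eudesman-3α-yl (2S,3S)-2,3-dimethyloxirane-2-carboxylate | CC(=O)O[C@]1(C)[C@H](OC(=O)[C@@]2(C)O[C@H]2C)CC[C@]2(C)CC(=O)[C@@H](C(C)C)C[C@@H]21 | target

## Step count and uncertain steps

Total step count: 20. Longest linear sequence: 17 steps (steps 1 to 14 and 18 to 20); the acid branch (steps 15 to 17) joins at step 18.

Steps least certain to work: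

Step 11 (key step). Most likely to go wrong: the small methyl group transfers slowly to a β-carbon that carries a β-branched chain, so conversion and facial selectivity can suffer. The aluminate enolate can also fail to alkylate before work-up, or MeLi can consume the iodide by exchange or substitution, leaving an uncyclised ketone. Ring B must moreover close through a transition state in which the isopropyl group is axial. Fallback: set out from 16, carry out the same copper-catalysed addition, and silylate the aluminium enolate 18 in the flask with Me3SiOTf. This gives the isolable trimethylsilyl enol ether F1, in which the C4=C5 regiochemistry is stored. Treat purified F1 with MeLi in THF and then add HMPA, so that a free lithium enolate, without aluminium and without excess organometallic, closes ring B. The sequence comes back to the route at 20.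

Step 8. Most likely to go wrong: Wurtz-type homocoupling while the allylic Grignard reagent forms, which wastes the chiral chloride, and migration of the skipped alkene into conjugation during the acid hydrolysis. Fallback: set out from 10, convert it with Bu3SnLi (THF, −78 °C) into the allylstannane F2, and couple F2 with commercial 3-bromocyclohex-2-en-1-one under Stille conditions [Pd(PPh3)4, CuI, CsF, DMF]. The bond is then made by cross-coupling instead of carbonyl addition, without magnesium or acid, and the route is rejoined at 14.

Step 13. Most likely to go wrong: the equilibration stalls at a mixture, or the enediolate leads on to transposition of the ketol (carbonyl to C3) or to loss of the cis fusion by exchange at C5. Fallback: set out from 21 and invert C3 kinetically by a Mitsunobu reaction with 4-nitrobenzoic acid (PPh3, DIAD, THF), which gives the 3α-(4-nitrobenzoate) F3. Brief methanolysis (K2CO3, MeOH, 0 °C) returns to the route at 22.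

Step 14. Most likely to go wrong: the basic Grignard reagent enolises the ketone instead of adding (recovered ketol, possible exchange at C5), or some methyl is delivered from the α face. Fallback: set out from 22 and methylenate the ketone with excess Ph3P=CH2 to the allylic alcohol F4. Epoxidise the new C4 methylidene group under hydroxyl direction [VO(acac)2, t-BuOOH], syn to the 3α-hydroxyl, to the spiro-epoxide F5 with oxygen on the α face. Open F5 at its CH2 carbon with LiEt3BH, which gives the 4β-methyl-4α-ol and rejoins the route at 23.

Step 19. Most likely to go wrong: acylation of the axial tertiary hydroxyl, flanked by the C3 ester and syn-axial to C9, is too slow, and forcing leads to elimination or acyl scrambling. Fallback: set out from 23 and form the cyclic orthoacetate F6 with MeC(OMe)3 and pyridinium tosylate. Open F6 with dilute aqueous acetic acid; the known preference of cis-diol orthoesters for the axial ester should give the 4α-acetate 3α-alcohol F7. Esterify O3 of F7 with 27 under the conditions of step 18 (through 28), which comes back to the route at 30.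

## Further compounds

F1 | step 11 | trimethylsilyl enol ether of the conjugate adduct (O–Si on C4, C4=C5, 10R, 7R) | C[Si](C)(C)OC1=C[C@@](C)(CC(=C)[C@@H](C(C)C)CI)CCC1
F2 | step 8 | tributyl{2-[(2R)-1-(tert-butyldimethylsilyloxy)-3-methylbutan-2-yl]prop-2-en-1-yl}stannane | CCCC[Sn](CCCC)(CCCC)CC(=C)[C@@H](C(C)C)CO[Si](C)(C)C(C)(C)C
F3 | step 13 | 3α-(4-nitrobenzoyloxy)-10β-methyl-7β-isopropyl-8-methylidene-5β-H-decalin-4-one | O=C1[C@H](OC(=O)c3ccc(cc3)[N+](=O)[O-])CC[C@]2(C)CC(=C)[C@@H](C(C)C)C[C@@H]21
F4 | step 14 | 10β-methyl-7β-isopropyl-4,8-dimethylidene-5β-H-decalin-3α-ol | C=C1[C@H](O)CC[C@]2(C)CC(=C)[C@@H](C(C)C)C[C@@H]21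
F5 | step 14 | 4α,15-epoxy-8-methylidene-5β-eudesman-3α-ol (spiro-epoxide, oxygen on the α face of C4) | O3C[C@]31[C@H](O)CC[C@]2(C)CC(=C)[C@@H](C(C)C)C[C@@H]21
F6 | step 19 | 3α,4α-O-(1-methoxyethylidene) orthoester of 23 (both epimers at the orthoester carbon) | COC3(C)O[C@]1(C)[C@H](O3)CC[C@]2(C)CC(=C)[C@@H](C(C)C)C[C@@H]21
F7 | step 19 | 4α-acetoxy-8-methylidene-5β-eudesman-3α-ol | CC(=O)O[C@]1(C)[C@H](O)CC[C@]2(C)CC(=C)[C@@H](C(C)C)C[C@@H]21
A1 | alternative 1 | 2-methoxy-5-methyl-1,4-benzoquinone | COC1=CC(=O)C(C)=CC1=O
A2 | alternative 1 | 2-(tert-butyldimethylsilyloxy)-3-isopropylbuta-1,3-diene | C=C(O[Si](C)(C)C(C)(C)C)C(=C)C(C)C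
A3 | alternative 1 | dichlorodiisopropoxytitanium TiCl2(OiPr)2 | CC(C)O[Ti](Cl)(Cl)OC(C)C
A4 | alternative 1 | enantiopure 1,1'-bi-2-naphthol (one atropisomer; the axis is not expressed in this SMILES) | Oc1ccc2ccccc2c1-c1c(O)ccc2ccccc12
A5 | alternative 1 | cis-fused methoxy enedione with the C8 silyl enol ether | O=C1C(OC)=CC(=O)[C@]2(C)CC(O[Si](C)(C)C(C)(C)C)=C(C(C)C)C[C@@H]21
A6 | alternative 2 | 3-methylcyclohex-2-en-1-one | CC1=CC(=O)CCC1
A7 | alternative 2 | allene (propa-1,2-diene) | C=C=C
A8 | alternative 2 | cis-6-methyl-8-methylidenebicyclo[4.2.0]octan-2-one | O=C1CCC[C@]2(C)CC(=C)[C@@H]21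
A9 | alternative 3 | 3-acetyl-3-hydroxy cis-hydrindane precursor (carbinol epimer whose chelated shift gives the 4α-hydroxyl) | CC(=O)[C@@]1(O)CC[C@]2(C)CC(=O)[C@@H](C(C)C)C[C@@H]21
A10 | alternative 3 | aluminium tri-tert-butoxide Al(OtBu)3 | CC(C)(C)O[Al](OC(C)(C)C)OC(C)(C)C
A11 | alternative 3 | cis-decalin 4α-hydroxy-4β-methyl-3,8-dione | O[C@]1(C)C(=O)CC[C@]2(C)CC(=O)[C@@H](C(C)C)C[C@@H]21
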